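Labdane numbering is used throughout. Ring A is C1–C5 and C10; ring B is C5–C10. C17 is the methylene carbon on C8. C18 is the methyl and C19 the CH2O group on C4. C20 is the methyl on C10, and the chain is C11–C12–C13(C16)–C14–C15. "C20 face" means the face of the decalin that carries C20.

## The problem

Compound 24 is an ent-labdane. It is a trans-decalin with an exocyclic methylene C8=C17, the chain C11–C15 (acid at C15) on C9, C20 on C10, and C18 plus the acylated hydroxymethyl group C19 on C4; the configuration is 4R,5S,9R,10S,13R,2'R. The hard part is the triad C4–C5–C10. Two quaternary carbons flank one methine, and C19 is axial and 1,3-diaxial to C20, while CH3 and CH2O on C4 differ too little in size for a preset C4 to steer C10, or the reverse. Once C10 is fixed, C20 shields one face of both rings, so C5 and C9 can be set from it by delivering hydrogen to the open face; C9 can also be equilibrated next to a C8 carbonyl. C13 and C2' are out of reach of any ring stereocentre and must arrive with their fragments. The 8(17)-alkene isomerises in acid and takes up hydrogen or borane faster than any ring alkene, so it has to come late; C2' is α to an ester carbonyl and will not survive strong base; the C19 ester is neopentylic, which distinguishes it from a C15 ester. The enabling feature lies in ring B, where C10 sits between C5 and C9: if both are written as carbonyls, ring B becomes the Cs-symmetric 2-methylcyclohexane-1,3-dione with C10 prochiral, and because C4 is α to the carboxyl-level carbon C19, the most crowded bond of the molecule, C4–C5, becomes an aldol bond between an ester enolate and one of two enantiotopic ketones.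

## Retrosynthesis

**24 ⇒ 23 ⇒ 22 (C15–OMe, then C8=C17).** The acid is released last from methyl ester 23, because the unhindered C15 ester can be told apart from the neopentylic C19 ester. The C8=C17 bond is then cut to give ketone 22. Eliminating a C8 carbinol instead would give mixtures of alkene isomers, whereas the ketone keeps C9 epimerisable towards the equatorial chain. The forward step is a methylenation that spares two esters.

**22 ⇒ 21 ⇒ 19 (C8–O).** The C8 oxygen is traced to the trisubstituted alkene C8=C9 of 19. Alkylating a C8 ketone at C9 would have to win against C7 and against the neighbouring quaternary C10. Hydroboration instead puts boron on C8 and hydrogen on C9 from the face opposite to C20, which fixes C9 directly.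

**19 ⇒ 14 + 17 (C9–C11).** This cut removes the whole chain in one sp2–sp3 coupling. Cuts at C11–C12 or C12–C13 would leave functional carbon on the ring and place C13 next to the reacting site. Iodide 17 derives from half-ester 15 through alcohol 16, so C13 is bought. The coupling has to work at a vinyl triflate next to a quaternary carbon.

**14 ⇒ 12 + 13; 12 ⇒ 11 ⇒ 10.** The acyl group 13 is attached while the ring carries only a vinyl triflate, so no protecting group is needed for C19–OH. Alcohol 12 comes from ester 11, and 11 from ketone 10. Enolisation of 10 can occur only at C8.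

**10 ⇒ 9 ⇒ 8 (adding O at C5).** A hydroxyl on C5 turns the array C19–C4–C5 into a β-hydroxy ester. Its removal has no regiochemical choice, since C4 and C10 carry no hydrogen. The resulting C5=C6 alkene 9 has one face closed by C19 and C20.

**8 ⇒ 5 (C4–C5, the key cut).** This breaks the bond between the quaternary C4 and the carbon that lies between both quaternary centres. Three stereocentres and ring A disappear, leaving the achiral enoate-dione 5. The forward reaction must generate the ester enolate regiospecifically by hydride addition to C3, choose one of two enantiotopic ketones, and place C19 on the C20 face.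

**5 ⇒ 3 + 4; 3 ⇒ 1 + 2.** The C3=C4 bond is an olefination of aldehyde 3 with ylide 4. The C1–C10 bond is a Michael addition of dione 1 to acrolein 2. All four compounds are commercial or one step away.

## Roads not taken

**Alternative 1:** (the most obvious) cut C4–C5 and C9–C10 together in a polyene bicyclisation.
- Forward step: in the form that can carry an axial C19 carbon, β-keto ester A1 undergoes Mn(III)/Cu(II) oxidative radical bicyclisation to A2.
- The only stereocentre of A1 (C13) is too far from the forming centres, so both decalin antipodes would form beside each other unless an auxiliary is added and later removed.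
- The cationic version cannot start at an alkene that bears the C19 oxygen, because that oxygen deactivates it.
- The C3 ketone of A2 would have to be deleted in the presence of the 8(17)-alkene.
- The E,E-diene chain of A1 costs more steps than the whole run-up to 5.

**Alternative 2:** cut C4–C18 and C4–C19 on a C3 ketone.
- Forward step: start from the Wieland–Miescher ketone A3 (R antipode), then ketalisation, reductive carbomethoxylation and methylation give A4.
- The annulation sets C10 only. C4 needs two further C–C bond formations, C5 a dissolving-metal step, and both the C3 oxygen and the ketal must be removed before 10 is reached.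
- The chosen plan forms the same ring without a C3 oxygen and sets C4 and C10 in one catalytic step from a two-step precursor.

**Alternative 3:** chiral pool, cutting C12=C13 and C3–O of andrographolide A5.
- Forward step: the decalin of A5 already has the right configuration, the axial C19–OH and the 8(17)-alkene; the key step would be oxidative cleavage of its acetonide to aldehyde A6.
- The electron-poor C12=C13 bond would have to be cleaved beside the more electron-rich 8(17)-alkene.
- C3–OH must be told apart from C19–OH and removed by radical deoxygenation.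
- The chain must be rebuilt and C13 set by a catalyst anyway, and any saturation must spare the 8(17)-alkene.
- This is a degradation rather than a synthesis, and it would not be shorter.

Key step: step 3

Remark 1: acid 13 and half-ester 15 are taken as purchasable single enantiomers.
Remark 2: the sense of induction of the ligand in step 3 cannot be predicted; all structures are drawn for the ligand antipode that gives 8.

## Route

Step 1
Reactants: 1 2-methylcyclohexane-1,3-dione; 2 acrolein
Product: 3 3-(1-methyl-2,6-dioxocyclohexyl)propanal
Conditions: H2O, rt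
Reagents that add atoms: none
Why: Michael addition of the acidic dione to acrolein makes the future C10 a prochiral quaternary carbon. The neutral medium should keep the aldehyde from intramolecular aldolisation.

Step 2
Reactants: 3 3-(1-methyl-2,6-dioxocyclohexyl)propanal; 4 methyl 2-(triphenyl-λ5-phosphanylidene)propanoate
Product: 5 methyl (E)-2-methyl-5-(1-methyl-2,6-dioxocyclohexyl)pent-2-enoate
Conditions: CH2Cl2, rt
Reagents that add atoms: none
Why: Wittig olefination with a stabilised ylide should touch only the aldehyde, not the hindered ketones, and give the E-trisubstituted enoate.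

Step 3
Reactants: 5 methyl (E)-2-methyl-5-(1-methyl-2,6-dioxocyclohexyl)pent-2-enoate
Product: 8 methyl (1R,4aR,8aS)-8a-hydroxy-1,4a-dimethyl-5-oxodecahydronaphthalene-1-carboxylate, via copper enolate 6 (not isolated), via silyl ether 7 (not isolated)
Conditions: Cu(OAc)2·H2O (5 mol %), SEGPHOS (one antipode, 5.5 mol %), PhSiH3 (1.5 equiv), toluene, −20 °C; then 1 M HCl, THF, 0 °C
Reagents that add atoms: none
Why: Proposed new method: L*Cu–H (from the copper salt and the silane) adds hydride to C3 of the enoate, the copper ketene acetal 6 attacks one ring carbonyl (C5) through a closed six-membered transition state in which copper bridges both oxygens, and σ-bond metathesis of the copper aldolate with the silane gives 7 and returns Cu–H; acid then frees 8. The closest known reaction type is the Cu–H-catalysed domino conjugate reduction/aldol cyclisation of α-unsubstituted enoates tethered to 2-alkyl-2-methyl-1,3-diones, which desymmetrises the dione; new here is the α-methyl group, which makes the nucleophile a tetrasubstituted enolate and C4 quaternary. Ring A closes in a 6-(enolexo)-exo-trig aldol mode. C10 is set by the ligand, which decides which of the two enantiotopic carbonyl groups is attacked. C5 follows from the tether, which should bring O5 cis to C20 (cis-ketol); this centre is erased in step 4. C4 is set by the closed transition state, which needs C19 gauche to O5: every such arrangement that puts C18 on the C20 face pays a methyl/methyl 1,3-diaxial contact, so the flat ketene-acetal carbon C19 should take that place and end cis to C20 as the target demands. The step needs 1,4-reduction ahead of carbonyl hydrosilylation, which the substrate favours because both ketones are neopentylic while the enoate is the only conjugate acceptor, and it needs C–C bond formation ahead of O-silylation of 6, which the intramolecular six-ring closure favours.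

Step 4
Reactants: 8 methyl (1R,4aR,8aS)-8a-hydroxy-1,4a-dimethyl-5-oxodecahydronaphthalene-1-carboxylate
Product: 9 methyl (1R,4aR)-1,4a-dimethyl-5-oxo-1,2,3,4,4a,5,6,7-octahydronaphthalene-1-carboxylate
Conditions: SOCl2, pyridine, CH2Cl2, −10 → 0 °C
Reagents that add atoms: none
Why: E2-type dehydration proceeds through the tertiary chlorosulfite. C4 and C10 are quaternary, so only C6 offers β-hydrogens and only the C5=C6 alkene can form. The buffered medium should avoid cationic methyl shifts and retro-aldol cleavage.

Step 5
Reactants: 9 methyl (1R,4aR)-1,4a-dimethyl-5-oxo-1,2,3,4,4a,5,6,7-octahydronaphthalene-1-carboxylate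
Product: 10 methyl (1R,4aR,8aS)-1,4a-dimethyl-5-oxodecahydronaphthalene-1-carboxylate
Conditions: H2 (4 bar), 10% Pd/C, EtOAc, rt
Reagents that add atoms: none
Why: In this heterogeneous hydrogenation, axial C20 and the pseudoaxial ester C19 close one face, so hydrogen should reach C5 from the opposite face and give the trans-decalin. This is as known for Δ5-octalins with 4,4,10-substitution. Ketone and ester are inert.

Step 6
Reactants: 10 methyl (1R,4aR,8aS)-1,4a-dimethyl-5-oxodecahydronaphthalene-1-carboxylate
Product: 11 methyl (1R,4aR,8aS)-1,4a-dimethyl-5-(trifluoromethylsulfonyloxy)-1,2,3,4,4a,7,8,8a-octahydronaphthalene-1-carboxylate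
Conditions: KHMDS, THF, −78 °C; PhNTf2, −78 → 0 °C; aq. work-up
Reagents that add atoms: N-phenylbis(trifluoromethanesulfonimide), O=S(=O)(N(c1ccccc1)S(=O)(=O)C(F)(F)F)C(F)(F)F
Why: Enolate O-triflation. C10 is quaternary and the ester has no α-hydrogen, so deprotonation can occur only at C8.

Step 7
Reactants: 11 methyl (1R,4aR,8aS)-1,4a-dimethyl-5-(trifluoromethylsulfonyloxy)-1,2,3,4,4a,7,8,8a-octahydronaphthalene-1-carboxylate
Product: 12 (4aR,5R,8aR)-5-(hydroxymethyl)-5,8a-dimethyl-3,4,4a,5,6,7,8,8a-octahydronaphthalen-1-yl trifluoromethanesulfonate
Conditions: DIBAL-H (2.5 equiv), CH2Cl2, −78 → 0 °C; aq. work-up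
Reagents that add atoms: none
Why: Hydride reduction of the ester to the primary alcohol. Hydride attack is little affected by the axial, neopentylic position, and vinyl triflates are inert to DIBAL-H.

Step 8
Reactants: 12 (4aR,5R,8aR)-5-(hydroxymethyl)-5,8a-dimethyl-3,4,4a,5,6,7,8,8a-octahydronaphthalen-1-yl trifluoromethanesulfonate; 13 (R)-2-methylbutanoic acid
Product: 14 [(1R,4aR,8aR)-1,4a-dimethyl-5-(trifluoromethylsulfonyloxy)-1,2,3,4,4a,7,8,8a-octahydronaphthalen-1-yl]methyl (2R)-2-methylbutanoate
Conditions: DCC, DMAP, CH2Cl2, 0 °C → rt
Reagents that add atoms: none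
Why: Steglich esterification. The alcohol is hindered but primary, and carbodiimide activation avoids the ketene pathway, so C2' should be kept.

Step 9
Reactants: 15 (3R)-5-methoxy-3-methyl-5-oxopentanoic acid
Product: 16 methyl (3R)-5-hydroxy-3-methylpentanoate
Conditions: BH3·SMe2 (1.05 equiv), THF, −10 °C → rt; H2O
Reagents that add atoms: none
Why: Borane reduces the free acid much faster than the methyl ester. C13 is untouched, and the product is used at once to forestall lactonisation.

Step 10
Reactants: 16 methyl (3R)-5-hydroxy-3-methylpentanoate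
Product: 17 methyl (3S)-5-iodo-3-methylpentanoate
Conditions: I2, PPh3, imidazole, CH2Cl2, 0 °C
Reagents that add atoms: iodine, II
Why: Appel-type iodination of a primary alcohol. The descriptor changes only because iodine changes the priorities.

Step 11
Reactants: 14 [(1R,4aR,8aR)-1,4a-dimethyl-5-(trifluoromethylsulfonyloxy)-1,2,3,4,4a,7,8,8a-octahydronaphthalen-1-yl]methyl (2R)-2-methylbutanoate; 17 methyl (3S)-5-iodo-3-methylpentanoate
Product: 19 methyl (4R,5S,10R,13R)-19-[(2R)-2-methylbutanoyloxy]-17-norlabd-8-en-15-oate, via alkylzinc iodide 18 (not isolated)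
Conditions: 17, Zn dust, LiCl, THF, 40 °C; then 14, Pd(dppf)Cl2 (5 mol %), THF/NMP, 50 °C
Reagents that add atoms: none
Why: Negishi sp2–sp3 coupling forms C9–C11. The alkylzinc reagent tolerates both esters, and the wide-bite-angle ligand should suppress β-hydride elimination.

Step 12
Reactants: 19 methyl (4R,5S,10R,13R)-19-[(2R)-2-methylbutanoyloxy]-17-norlabd-8-en-15-oate
Product: 21 methyl (4R,5S,8S,9S,10R,13R)-8-hydroxy-19-[(2R)-2-methylbutanoyloxy]-17-norlabdan-15-oate, via alkylborane 20 (not isolated)
Conditions: BH3·THF, THF, 0 °C → rt; then 30% H2O2, aq. NaOAc, 0 °C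
Reagents that add atoms: hydrogen peroxide, OO
Why: Hydroboration–oxidation puts boron on the less substituted C8. The syn addition should occur on the face opposite to C20, so C9 receives its hydrogen on that face and the chain becomes equatorial. Buffered oxidation spares the esters.

Step 13
Reactants: 21 methyl (4R,5S,8S,9S,10R,13R)-8-hydroxy-19-[(2R)-2-methylbutanoyloxy]-17-norlabdan-15-oate
Product: 22 methyl (4R,5S,9S,10R,13R)-19-[(2R)-2-methylbutanoyloxy]-8-oxo-17-norlabdan-15-oate
Conditions: Dess–Martin periodinane, CH2Cl2, rt
Reagents that add atoms: none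
Why: Neutral oxidation of the secondary alcohol. The equatorial chain at C9 is also the thermodynamic arrangement next to the ketone.

Step 14
Reactants: 22 methyl (4R,5S,9S,10R,13R)-19-[(2R)-2-methylbutanoyloxy]-8-oxo-17-norlabdan-15-oate
Product: 23 methyl (4R,5S,9R,10S,13R)-19-[(2R)-2-methylbutanoyloxy]labd-8(17)-en-15-oate
Conditions: MePPh3Br (1.6 equiv), KOtBu (1.5 equiv), THF, 0 °C; then 22, 0 °C → rt
Reagents that add atoms: methyltriphenylphosphonium bromide, C[P+](c1ccccc1)(c1ccccc1)c1ccccc1.[Br-]
Why: Wittig methylenation, well known on 8-oxo-17-norlabdanes. The ylide is too weak a base to deprotonate the esters, and keeping the salt in excess over the base leaves no free alkoxide, so C2' and the C15 ester should be safe.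

Step 15
Reactants: 23 methyl (4R,5S,9R,10S,13R)-19-[(2R)-2-methylbutanoyloxy]labd-8(17)-en-15-oate
Product: 24 (4R,5S,9R,10S,13R)-19-[(2R)-2-methylbutanoyloxy]labd-8(17)-en-15-oic acid
Conditions: LiOH, THF/MeOH/H2O, 0 °C → rt; then 1 M HCl to pH 3–4, 0 °C
Reagents that add atoms: lithium hydroxide, [Li+].[OH-]
Why: In this saponification the unhindered methyl ester should react far faster than the neopentylic ester of an α-branched acid. Brief cold acidification should not isomerise the 8(17)-alkene.

## Compound list

1 | 2-methylcyclohexane-1,3-dione | CC1C(=O)CCCC1=O | starting material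
2 | acrolein | C=CC=O | starting material
3 | 3-(1-methyl-2,6-dioxocyclohexyl)propanal | O=CCCC1(C)C(=O)CCCC1=O | intermediate
4 | methyl 2-(triphenyl-λ5-phosphanylidene)propanoate | COC(=O)C(C)=P(c1ccccc1)(c1ccccc1)c1ccccc1 | starting material
5 | methyl (E)-2-methyl-5-(1-methyl-2,6-dioxocyclohexyl)pent-2-enoate | COC(=O)/C(C)=C/CCC1(C)C(=O)CCCC1=O | intermediate
6 | copper(I) ketene acetal from hydride addition to C3 of 5 (ligand omitted) | COC(O[Cu])=C(C)CCCC1(C)C(=O)CCCC1=O | intermediate
7 | O-phenylsilyl ether of 8 | C1CC[C@@]2(O[SiH2]c3ccccc3)[C@](C)(C(=O)OC)CCC[C@@]2(C)C1=O | intermediate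
8 | methyl (1R,4aR,8aS)-8a-hydroxy-1,4a-dimethyl-5-oxodecahydronaphthalene-1-carboxylate (ester, OH and angular methyl on one face) | C1CC[C@@]2(O)[C@](C)(C(=O)OC)CCC[C@@]2(C)C1=O | intermediate
9 | methyl (1R,4aR)-1,4a-dimethyl-5-oxo-1,2,3,4,4a,5,6,7-octahydronaphthalene-1-carboxylate | C1CC=C2[C@](C)(C(=O)OC)CCC[C@@]2(C)C1=O | intermediate
10 | methyl (1R,4aR,8aS)-1,4a-dimethyl-5-oxodecahydronaphthalene-1-carboxylate (trans-decalin) | C1CC[C@@H]2[C@](C)(C(=O)OC)CCC[C@@]2(C)C1=O | intermediate
11 | methyl (1R,4aR,8aS)-1,4a-dimethyl-5-(trifluoromethylsulfonyloxy)-1,2,3,4,4a,7,8,8a-octahydronaphthalene-1-carboxylate | C=1CC[C@@H]2[C@](C)(C(=O)OC)CCC[C@@]2(C)C=1OS(=O)(=O)C(F)(F)F | intermediate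
12 | (4aR,5R,8aR)-5-(hydroxymethyl)-5,8a-dimethyl-3,4,4a,5,6,7,8,8a-octahydronaphthalen-1-yl trifluoromethanesulfonate | C=1CC[C@@H]2[C@](C)(CO)CCC[C@@]2(C)C=1OS(=O)(=O)C(F)(F)F | intermediate
13 | (R)-2-methylbutanoic acid | CC[C@@H](C)C(=O)O | starting material
14 | [(1R,4aR,8aR)-1,4a-dimethyl-5-(trifluoromethylsulfonyloxy)-1,2,3,4,4a,7,8,8a-octahydronaphthalen-1-yl]methyl (2R)-2-methylbutanoate | C=1CC[C@@H]2[C@](C)(COC(=O)[C@H](C)CC)CCC[C@@]2(C)C=1OS(=O)(=O)C(F)(F)F | intermediate
15 | (3R)-5-methoxy-3-methyl-5-oxopentanoic acid | OC(=O)C[C@@H](C)CC(=O)OC | starting material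
16 | methyl (3R)-5-hydroxy-3-methylpentanoate | OCC[C@@H](C)CC(=O)OC | intermediate
17 | methyl (3S)-5-iodo-3-methylpentanoate | ICC[C@@H](C)CC(=O)OC | intermediate
18 | [(3S)-5-methoxy-3-methyl-5-oxopentyl]zinc iodide | I[Zn]CC[C@@H](C)CC(=O)OC | intermediate
19 | methyl (4R,5S,10R,13R)-19-[(2R)-2-methylbutanoyloxy]-17-norlabd-8-en-15-oate | C=1CC[C@@H]2[C@](C)(COC(=O)[C@H](C)CC)CCC[C@@]2(C)C=1CC[C@@H](C)CC(=O)OC | intermediate
20 | monoalkylborane of 19 (BH2 on C8 and H on C9, both on the face opposite to C20) | B[C@H]1CC[C@@H]2[C@](C)(COC(=O)[C@H](C)CC)CCC[C@@]2(C)[C@@H]1CC[C@@H](C)CC(=O)OC | intermediate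
21 | methyl (4R,5S,8S,9S,10R,13R)-8-hydroxy-19-[(2R)-2-methylbutanoyloxy]-17-norlabdan-15-oate | O[C@H]1CC[C@@H]2[C@](C)(COC(=O)[C@H](C)CC)CCC[C@@]2(C)[C@@H]1CC[C@@H](C)CC(=O)OC | intermediate
22 | methyl (4R,5S,9S,10R,13R)-19-[(2R)-2-methylbutanoyloxy]-8-oxo-17-norlabdan-15-oate | O=C1CC[C@@H]2[C@](C)(COC(=O)[C@H](C)CC)CCC[C@@]2(C)[C@@H]1CC[C@@H](C)CC(=O)OC | intermediate
23 | methyl (4R,5S,9R,10S,13R)-19-[(2R)-2-methylbutanoyloxy]labd-8(17)-en-15-oate | C=C1CC[C@@H]2[C@](C)(COC(=O)[C@H](C)CC)CCC[C@@]2(C)[C@@H]1CC[C@@H](C)CC(=O)OC | intermediate
24 | (4R,5S,9R,10S,13R)-19-[(2R)-2-methylbutanoyloxy]labd-8(17)-en-15-oic acid (CNP0365997.1) | C=C1CC[C@@H]2[C@](C)(COC(=O)[C@H](C)CC)CCC[C@@]2(C)[C@@H]1CC[C@@H](C)CC(=O)O | target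

## Step count and least certain steps

Total: 15 steps. Longest linear sequence: 13 steps (steps 1–8 and 11–15); steps 9 and 10 form the side branch.

**Step 3 (key step, proposed new method).**
- What may go wrong: the crowded tetrasubstituted enolate may be silylated or protonated before the C–C bond forms, giving plain conjugate reduction. Hydrosilylation of a ring ketone may compete with the slower reduction of the trisubstituted enoate. The preference for placing C19 on the C20 face may erode if an open transition state takes part.
- Fallback (known chemistry, from 3 back to 9): aldehyde 3 is olefinated with methyl (triphenylphosphoranylidene)acetate to the α-unsubstituted enoate F1. The Cu–H reductive aldol cyclisation, now within its demonstrated substrate class, gives the ketol ester F2. Dehydration with SOCl2/pyridine gives the conjugated ester F3, and the C9 ketone is masked as the dioxolane F4. Deconjugative α-methylation of the extended enolate (LDA, DMPU, MeI) should bring C18 in on the face opposite to C20 and move the double bond to C5=C6, giving the ketal ester F5. Aqueous acid then returns the route to 9.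

**Step 5.**
- What may go wrong: slow or incomplete hydrogen uptake, because the C5=C6 bond lies between two quaternary carbons and adsorbs poorly on the metal.
- Fallback (from 8 back to 10): the alkene is bypassed. Ketol 8 is acylated with methyl chlorooxoacetate/DMAP to the methyl oxalate F6, and tin hydride reduction (Bu3SnH, AIBN, toluene, reflux) generates the C5 radical. It should take hydrogen on the face opposite to C19 and C20 and give 10 directly.

**Step 11.**
- What may go wrong: sluggish oxidative addition and transmetalation at the triflate next to quaternary C10, which leaves time for β-hydride elimination or protodemetalation of the alkyl partner.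
- Fallback (from 14 back to 19): the smallest possible partner is coupled first. Stille vinylation (tributyl(vinyl)stannane, LiCl, Pd(0)) gives the diene F7, and 9-BBN adds to the terminal vinyl group to give the B-alkyl borane F8. Suzuki coupling with methyl (E)-3-iodobut-2-enoate gives the dienoate F9. A ligand-controlled Cu–H conjugate reduction then sets C13 and gives 19.

**Step 12.**
- What may go wrong: partial reduction of the C15 methyl ester by borane while the hindered alkene reacts slowly, or incomplete conversion.
- Fallback (from 19 back to 22): mCPBA epoxidation on the face opposite to C20 gives the epoxide F10. Lewis-acid rearrangement (BF3·OEt2, −78 °C) opens it at tertiary C9 with a hydride shift from C8. Equilibration with DBU then gives ketone 22 with the equatorial chain.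

**Step 15.**
- What may go wrong: loss of selectivity between the two esters on prolonged exposure, or slow epimerisation at C2' in the basic medium.
- Fallback (from 23 to 24): alkyl–oxygen instead of acyl–oxygen cleavage. LiI in hot pyridine attacks the methyl carbon by SN2, a path closed to the neopentylic C19; no new compound is involved.

## Further compounds

F1 | step 3 | methyl (E)-5-(1-methyl-2,6-dioxocyclohexyl)pent-2-enoate | COC(=O)/C=C/CCC1(C)C(=O)CCCC1=O
F2 | step 3 | methyl 8a-hydroxy-4a-methyl-5-oxodecahydronaphthalene-1-carboxylate (ester, OH and methyl cis; same absolute series as 8) | C1CC[C@@]2(O)[C@H](C(=O)OC)CCC[C@@]2(C)C1=O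
F3 | step 3 | methyl (4aR)-4a-methyl-5-oxo-2,3,4,4a,5,6,7,8-octahydronaphthalene-1-carboxylate | C1CCC2=C(C(=O)OC)CCC[C@@]2(C)C1=O
F4 | step 3 | ethylene ketal of F3 at the ring ketone | C1CCC2=C(C(=O)OC)CCC[C@@]2(C)C13OCCO3
F5 | step 3 | ethylene ketal of 9 | C1CC=C2[C@](C)(C(=O)OC)CCC[C@@]2(C)C13OCCO3
F6 | step 5 | methyl oxalate ester of ketol 8 | C1CC[C@@]2(OC(=O)C(=O)OC)[C@](C)(C(=O)OC)CCC[C@@]2(C)C1=O
F7 | step 11 | C9-vinyl diene from 14 | C=1CC[C@@H]2[C@](C)(COC(=O)[C@H](C)CC)CCC[C@@]2(C)C=1C=C
F8 | step 11 | 9-BBN adduct of F7 at C12 | C=1CC[C@@H]2[C@](C)(COC(=O)[C@H](C)CC)CCC[C@@]2(C)C=1CCB3C4CCCC3CCC4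
F9 | step 11 | methyl (13E)-19-[(2R)-2-methylbutanoyloxy]-17-norlabda-8,13-dien-15-oate | C=1CC[C@@H]2[C@](C)(COC(=O)[C@H](C)CC)CCC[C@@]2(C)C=1CC/C(C)=C/C(=O)OC
F10 | step 12 | 8,9-epoxide of 19 (oxygen on the face opposite to C20) | [C@H]12CC[C@@H]3[C@](C)(COC(=O)[C@H](C)CC)CCC[C@@]3(C)[C@]1(O2)CC[C@@H](C)CC(=O)OC
F0 | step 15 | none | none
A1 | alternative 1 | dimethyl (6E,10E,14R)-2,6,10,14-tetramethyl-3-oxohexadeca-6,10-dienedioate | COC(=O)C(C)C(=O)CC/C(C)=C/CC/C(C)=C/CC[C@@H](C)CC(=O)OC
A2 | alternative 1 | dimethyl 3-oxo-ent-labd-8(17)-ene-15,19-dioate (13R) | C=C1CC[C@@H]2[C@](C)(C(=O)OC)C(=O)CC[C@@]2(C)[C@@H]1CC[C@@H](C)CC(=O)OC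
A3 | alternative 2 | (8aR)-8a-methyl-3,4,8,8a-tetrahydronaphthalene-1,6(2H,7H)-dione (Wieland–Miescher ketone, R antipode) | C1CCC2=CC(=O)CC[C@@]2(C)C1=O
A4 | alternative 2 | 3-oxo analogue of 10 with the C9 ketone as ethylene ketal | C1CC[C@@H]2[C@](C)(C(=O)OC)C(=O)CC[C@@]2(C)C13OCCO3
A5 | alternative 3 | andrographolide | C=C1CC[C@@H]2[C@](C)(CO)[C@H](O)CC[C@@]2(C)[C@@H]1C/C=C1/C(=O)OC[C@H]1O
A6 | alternative 3 | 3,19-O-isopropylidene C12 aldehyde from cleavage of C12=C13 | C=C1CC[C@@H]2[C@]3(C)COC(C)(C)O[C@@H]3CC[C@@]2(C)[C@@H]1CC=O
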